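The earlier runs and the new flask are calculated on assumed constants.

The grey flask cannot reach full conversion by 12 h at its late pace. At 3.1 h it has made 0.0837 M of product, so c(substrate) is still 0.0663 M. Turning that much by 12 h asks for 0.00745 M h⁻¹, but its last step ran at 0.00292 M h⁻¹, which is slower.

| flask | substrate | coupling partner | free catalyst | time |
|---|---|---|---|---|
| grey | 0.150 M | 0.450 M | 0.00750 M |  |
| violet | 0.300 M | 0.450 M | 0.00750 M |  |
| green | 0.150 M | 0.900 M | 0.00750 M |  |
| blue | 0.150 M | 0.450 M | 0.00370 M |  |
| red | 0.150 M | 0.450 M | 0.00750 M | 12 h |

| grey run: time / h | grey run: [product] / M | violet run: time / h | violet run: [product] / M | green run: time / h | green run: [product] / M | blue run: time / h | blue run: [product] / M |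
|---|---|---|---|---|---|---|---|
| 0.12 | 0.0345 | 0.12 | 0.0656 | 0.12 | 0.0462 | 0.12 | 0.0243 |
| 0.21 | 0.0454 | 0.21 | 0.0864 | 0.21 | 0.0589 | 0.21 | 0.0327 |
| 0.36 | 0.0564 | 0.36 | 0.1042 | 0.36 | 0.0697 | 0.36 | 0.0420 |
| 0.62 | 0.0664 | 0.62 | 0.1180 | 0.62 | 0.0792 | 0.62 | 0.0505 |
| 1.1 | 0.0750 | 1.1 | 0.1298 | 1.1 | 0.0877 | 1.1 | 0.0574 |
| 1.8 | 0.0799 | 1.8 | 0.1351 | 1.8 | 0.0930 | 1.8 | 0.0630 |
| 3.1 | 0.0837 | 3.1 | 0.1361 | 3.1 | 0.0965 | 3.1 | 0.0668 |

(readings scatter by 4 × 10⁻⁴ M)

- Overall: substrate + coupling partner -> product, with free catalyst as catalyst.
- Constant volume, constant temperature.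
- "The second partner" is coupling partner.
- An order is taken over about fifteen percent of the charge, up and down.

- how the opening rate goes with [free catalyst] round the charge of the grey run: the exponent of the rate at two percent of substrate gone to product
- how the opening rate goes with [substrate] round the charge of the grey run: the exponent of the rate at two percent of substrate gone to product (one fixed amount of product, the same in the runs compared)
- product in the red run at 12 h, as a share of the substrate charged

The red run repeats the grey charge, so I read grey for red and keep a ledger of substrate, the smaller charge.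

The first entry is what stands made in the grey run at 3.1 h: 55.8 % of the charge. The second entry is what the late rate still adds, and I compute it as a correction. The grey step from 1.1 h to 1.8 h ran at 0.00700 M h⁻¹, faster than the last step. Their midpoints lie 1.00 h apart, so the late rate falls by 0.873 h⁻¹. This fractional fall of the rate per hour is the fade constant.

Brought forward to 3.1 h, I put the grey rate at 0.00166 M h⁻¹. A rate fading this way adds about rate over fade constant, so I put what is still to come at 0.00190 M, or 1.26 % of the charge. This entry is soft: the last step of 0.00380 M carries a scatter of 5.66 × 10⁻⁴ M.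

The third entry closes the books: on this reckoning 42.9 % of the charge stays as substrate. My figure for the red run is therefore 57.1 %. I reckon no orders of my own.

The forecast gives 58 %, within 56 % to 61.5 %, which is above my figure. Its ground is that “Grey's late rate, about 0.002 M/h and falling by roughly 0.9 per hour, adds only a few mM”. For the opening orders it gives 0.95 in substrate and 0.6 in free catalyst.

    2 active catalyst ⇌ catalyst dimer, settled at all times (1740 M⁻¹)
    active catalyst + substrate + coupling partner → product + active catalyst (7596 M⁻² h⁻¹)
    free catalyst → active catalyst (54.00 h⁻¹)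
    2 coupling partner → lost reagent (16.34 M⁻¹ h⁻¹)

The flask gives 57.5 %, with opening orders 0.83 in substrate and 0.46 in free catalyst, the latter lower than the forecast's. With 0.493 of the grey catalyst, the blue run has 0.71 of the grey rate at one fixed amount of product. At 12 h the red run stands 0.00262 M above the last grey reading, against my 0.00190 M. Carried to the green run from its step ending at 1.8 h, the fade constant of 0.873 h⁻¹ gives 0.0973 M at 3.1 h, and the reading there is 0.0965 M.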